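## Structural features

The target is the caffeate of a trichodiene-type sesquiterpene alcohol. Ring A is a 2-methylidenecyclopentane (carbons A1–A5, A1 carrying the exocyclic CH2), ring B is a cyclohexene (carbons B1–B6, B3=B4, methyl on B4), and the two rings are joined only by the single bond A5–B1. Both carbons of that bond are quaternary and each bears a methyl group, so two contiguous all-carbon stereocentres (A5 S, B1 S) face each other across a freely rotating bond with no ring fusion to relay configuration. The third stereocentre, B5 (S), is a secondary allylic carbinol ester 1,3 to B1 across B6; its oxygen is cis to the A5 branch and trans to the B1 methyl on ring B. Fragile elements are the exocyclic methylene beside quaternary A5 (acid leads to cationic rearrangement), the allylic ester (ionisation, allylic transposition), the catechol (oxidation under base) and the cinnamate (conjugate addition). The real difficulty is the A5/B1 pair. The key step treats A5 and B1 as the two carbons of a former (Z)-tetrasubstituted alkene with cis methyl groups: B1 takes carbon B2 of an enone, A5 takes A4 by ring enlargement of a cyclobutanol whose carbinol carbon becomes A1, and the B5 oxygen, α to the B4 carbonyl, supplies a chelation handle that fixes the alkene face.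

## Logic of the disconnections

24 is cut at the ester C–O bond and at the two aryl O–Si bonds of 23, giving 19 and 22. The cinnamate and catechol would not survive organometallic or strongly basic steps, so they arrive last. The forward demand is acylation on oxygen with retention at B5: the B5 configuration of 19 is already that of 24, so an inverting esterification is excluded.

19 goes back through 18 and 17 to 16 and 15 by functional-group changes only: the benzyl O–C bond, the A1=CH2 bond (from the A1 ketone) and the B4–CH3 bond with the B3=B4 alkene (from the B4 ketone). This reduces the problem to a diketone whose carbonyls differ strongly in hindrance. The forward demands are attack of a methyl nucleophile on B4 only, dehydration towards B3 only, and debenzylation without acid.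

15 is cut at B1–B2 and A5–A4 to give 13. This is the strategic cut: it removes both rings and both quaternary stereocentres at once and leaves an acyclic chain with one stereocentre (B5) and one alkene geometry. The forward step must add the two new bonds anti across the alkene, choose the alkene face from B5, and beat proton-driven side paths.

13 is cut at B3–B4 (vinyl Grignard on a Weinreb amide) to 12, then at the amide and benzyl ether to 11 and 10. These are routine changes; the demand is that B5, now α to a carbonyl, is not epimerised.

10 is cut at B1–B6 into 6 and 7. B5 then comes from the chiral pool and B1 acts as the nucleophile. This avoids an allylic electrophile at B6 cis to the cyclobutanol oxygen, which would close to a spiro-dihydrofuran. The demand is transfer of a hindered alkenyl group to C3 of the glycidate with retention of alkene geometry.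

6 comes from 5, and 5 is cut at A5–A1 and B1–I into 1 and 2. Syn difunctionalisation of a symmetrical alkyne fixes the cis methyl groups without any regiochemical question. 22 comes from 20 by silylation.

## Other disconnections considered

Alternative 1: The cut is the B1–CH3 bond. The methyl is delivered as the methylene of a cyclopropane across B1–B6, ring B being drawn from an anisole by Birch reduction. The forward key step is a hydroxyl-directed cyclopropanation (Et2Zn, CH2I2) of allylic alcohol compound A2 syn to the B5 hydroxyl, giving compound A1. Oxidation at B5 and dissolving-metal opening of the B6–CH2 bond would later unveil the quaternary methyl.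
- In its favour: every operation is established chemistry, the directing effect is one of the most reliable ways to set a quaternary carbon relative to a carbinol, and the cyclopropyl ketone opening is regioselective.
- Against it here: the directing hydroxyl must lie on the face of the future methyl, which is opposite to the B5 oxygen of the target. It is then spent as a ketone, so B5 must be rebuilt at the end. Carbon A5 must be made beforehand as an enantioenriched quaternary α-aryl ketone, and its relation to B5 in compound A2 rests on a reagent-controlled reduction across a rotating bond. The B4 methyl and the B3=B4 alkene remain to be added, and carbon A1 needs a ketal.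
- Comparison: on structure, both plans set B1 from B5, but the chosen plan lets B1 fix A5 in the same event, whereas this one needs three separate stereo-events. On mechanism the alternative is the better one, since nothing in it is unprecedented. On step economy the chosen plan is shorter (14 steps against an estimated 18 or more).

Alternative 2: The cuts are B4–B5 and B2–B3. Ring B is assembled from the prochiral cyclobutanone compound A4 and 1-(trimethylsilyl)propyne. The forward key step uses Ni(cod)2 with a chiral phosphine: oxidative cyclisation of carbonyl and alkyne, β-carbon elimination of one of the two B5–CH2 bonds, and reductive elimination, giving cyclohexenone compound A3.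
- In its favour: ring B arrives with the B4 methyl, the B3=B4 unsaturation and a B5 carbonyl already in place. On this point it is better than the chosen plan, which must differentiate two ketones and control a dehydration. B1 is set by the catalyst.
- Against it here: compound A4 already contains the A5–B1 bond between two fully substituted carbons and the A5 stereocentre, so the central difficulty is moved into the preparation of compound A4. The two B5–CH2 bonds are diastereotopic, so the ligand must cooperate with or override the A5 centre. The alkyne must insert with its methyl end at the carbonyl. B5 would come from a late enone reduction, and the A1 oxygen needs deprotection, oxidation and olefination.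
- Comparison: on mechanism the nickel insertion is a known reaction class and is equal to or better than the chosen cascade in precedent, although its desymmetrising use on so hindered a substrate would also be an extension. On structure it creates one stereocentre where the chosen step creates two. On step economy it should be similar or somewhat longer.

Alternative 3: The cut is the bond between carbons A1 and A5. Ring A is closed last by carbenoid C–H insertion. In the forward key step Rh2(OAc)4 decomposes the diazo keto ester compound A6, and the carbenoid at carbon A1 inserts into the tertiary C–H bond of carbon A5 with retention, giving compound A5.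
- In its favour: the configuration of carbon A5 comes from the chiral pool (the methyl-bearing centre of citronellal) and is transferred stereospecifically. 1,5-Insertion into a tertiary C–H bond is the most favourable case of this chemistry, and the β-keto ester offers handles.
- Against it here: in compound A5 ring B is still symmetrical, so carbon B1 is not yet stereogenic and B5 carries no oxygen. Both would have to come from a later differentiation of the two halves of ring B under the sole influence of the neighbouring quaternary centre. The insertion site is flanked by quaternary B1. The ring A ketone must be deleted and the ester carbon turned into the methylene.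
- Comparison: on mechanism the alternative is the better one, because the insertion is well precedented. On the source of chirality the two plans are equal, both drawing one centre from the pool. On structure it leaves two of the three stereocentres unsolved. On step economy it is worse (estimated above 20 steps).

Key step: step 7

Assumption: the cyclobutanol of the cyclisation substrate is carried as its triethylsilyl ether and B5 keeps a benzyl ether. This changes only a spectator group, leaves the two bonds formed in the key step and both skeletons unchanged, and the silyl group is lost in that step.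

Remark: a check of the stereochemical bookkeeping shows that (Z) geometry plus anti addition gives the A5/B1 relation of 24, and that the B5 centre of 13 is already the B5 centre of 24. The end game therefore keeps B5 untouched and uses no inverting esterification.

## Route

Step 1
Reactants: 1 2-butyne, 2 cyclobutanone
Product: 5 1-[(2Z)-3-iodobut-2-en-2-yl]cyclobutan-1-ol, via titanacyclopropene 3 (not isolated), via oxatitanacyclopentene 4 (not isolated)
Conditions: Ti(O-i-Pr)4 (1.2 equiv), i-PrMgCl (2.4 equiv), Et2O, −78 to −50 °C; 2, −78 to −40 °C; I2, −78 °C to rt; aq. Na2S2O3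
Reagents that add atoms: iodine, II
Why: Alkyne–carbonyl coupling through a diisopropoxy(η2-alkyne)titanium complex (a divalent titanium equivalent made from Ti(O-i-Pr)4 and i-PrMgCl); the ketone inserts into one Ti–C bond and iodine cleaves the remaining alkenyl–Ti bond with retention. Syn addition across the symmetrical alkyne puts iodine and the carbinol carbon cis, so the two methyl groups are cis and there is no regiochemical issue.

Step 2
Reactants: 5 1-[(2Z)-3-iodobut-2-en-2-yl]cyclobutan-1-ol
Product: 6 triethyl({1-[(2Z)-3-iodobut-2-en-2-yl]cyclobutyl}oxy)silane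
Conditions: TESOTf (1.3 equiv), 2,6-lutidine (2 equiv), CH2Cl2, −78 to 0 °C
Reagents that add atoms: triethylsilyl trifluoromethanesulfonate, CC[Si](CC)(CC)OS(=O)(=O)C(F)(F)F
Why: Silylation of a hindered tertiary alcohol with a silyl triflate and a hindered base; the ether removes the acidic OH for the organometallic steps and for the cyclisation, and buffered conditions avoid acid-triggered ring enlargement.

Step 3
Reactants: 6 triethyl({1-[(2Z)-3-iodobut-2-en-2-yl]cyclobutyl}oxy)silane, 7 methyl (2S)-oxirane-2-carboxylate
Product: 10 methyl (2S,4Z)-2-hydroxy-4-methyl-5-{1-[(triethylsilyl)oxy]cyclobutyl}hex-4-enoate, via alkenyllithium 8 (not isolated), via alkenylmagnesium bromide 9 (not isolated)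
Conditions: t-BuLi (2.05 equiv), Et2O, −78 °C; MgBr2·OEt2 (1.1 equiv), −78 to −40 °C; CuBr·SMe2 (0.2 equiv), 7 (1.2 equiv), THF, −78 to −30 °C; aq. NH4Cl
Reagents that add atoms: none
Why: Iodine–lithium exchange proceeds with retention of alkene geometry, and the derived Grignard reagent opens the glycidic ester at the unsubstituted C3 under copper catalysis (SN2 epoxide opening of a glycidate), so the (S) centre of 7 becomes B5 unchanged. Ether solvent and low temperature are chosen to keep 1,4 O-to-C silyl migration in 8 slow.

Step 4
Reactants: 10 methyl (2S,4Z)-2-hydroxy-4-methyl-5-{1-[(triethylsilyl)oxy]cyclobutyl}hex-4-enoate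
Product: 11 methyl (2S,4Z)-2-(benzyloxy)-4-methyl-5-{1-[(triethylsilyl)oxy]cyclobutyl}hex-4-enoate
Conditions: BnBr (3 equiv), Ag2O (2 equiv), Et2O, 4 Å sieves, rt, dark
Reagents that add atoms: benzyl bromide, BrCc1ccccc1
Why: Silver-oxide-mediated O-benzylation is the neutral, non-epimerising Williamson variant for α-hydroxy esters; neither the silyl ether nor the alkene meets acid or strong base.

Step 5
Reactants: 11 methyl (2S,4Z)-2-(benzyloxy)-4-methyl-5-{1-[(triethylsilyl)oxy]cyclobutyl}hex-4-enoate
Product: 12 (2S,4Z)-2-(benzyloxy)-N-methoxy-N,4-dimethyl-5-{1-[(triethylsilyl)oxy]cyclobutyl}hex-4-enamide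
Conditions: MeNHOMe·HCl (3 equiv), i-PrMgCl (6 equiv), THF, −20 to 0 °C
Reagents that add atoms: N,O-dimethylhydroxylamine hydrochloride, CNOC.Cl
Why: Direct aminolysis of the ester by the magnesium amide of N,O-dimethylhydroxylamine (Weinreb amide formation); it runs below 0 °C without a Lewis acid, which should spare the silyl ether and the α-alkoxy stereocentre.

Step 6
Reactants: 12 (2S,4Z)-2-(benzyloxy)-N-methoxy-N,4-dimethyl-5-{1-[(triethylsilyl)oxy]cyclobutyl}hex-4-enamide
Product: 13 (4S,6Z)-4-(benzyloxy)-6-methyl-7-{1-[(triethylsilyl)oxy]cyclobutyl}octa-1,6-dien-3-one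
Conditions: vinylmagnesium bromide (2.5 equiv), THF, −78 to 0 °C; inverse quench into cold aq. NH4Cl; used at once
Reagents that add atoms: vinylmagnesium bromide, C=C[Mg]Br
Why: Weinreb ketone synthesis; the chelated tetrahedral intermediate prevents over-addition, and the inverse quench keeps the liberated hydroxylamine from adding to the new enone.

Step 7
Reactants: 13 (4S,6Z)-4-(benzyloxy)-6-methyl-7-{1-[(triethylsilyl)oxy]cyclobutyl}octa-1,6-dien-3-one
Product: 15 (2S,4S)-2-(benzyloxy)-4-methyl-4-[(1R)-1-methyl-2-oxocyclopentyl]cyclohexan-1-one, via aluminium enolate 14 (not isolated)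
Conditions: Me2AlCl (2.5 equiv), CH2Cl2 (0.01 M), −78 to −40 °C; aq. potassium sodium tartrate, then 1 M HCl–THF, 0 °C
Reagents that add atoms: none
Why: Proposed new method: Me2AlCl binds the B4 carbonyl and the B5 benzyloxy oxygen as a five-membered chelate, which raises the electrophilicity of the s-trans enone at carbon B2 and holds the ether in the carbonyl plane. The electron-rich tetrasubstituted alkene attacks B2 through carbon B1 (6-endo-trig at the enone, exo at the alkene; new B1–B2 bond, ring B), and the charge building at carbon A5 is discharged at once by anti 1,2-shift of a cyclobutane C–C bond pushed by the silyloxy oxygen (four- to five-membered ring enlargement; new A5–A4 bond, ring A; carbon A1 becomes C=O after loss of Et3SiCl). The closest known reaction types are Prins–pinacol and related cation–olefin cyclisations ended by semipinacol ring expansion of 1-alkenylcyclobutanol derivatives, and Lewis-acid-promoted enone–olefin cyclisations; using the enone as initiator of such a terminated cascade is the new element. Carbon B1 is controlled by the chelated B5 centre: in the chair transition state the benzyloxy group is equatorial because it must eclipse the chelated carbonyl, and the bulky alkene terminus that becomes A5 is equatorial, so the B1 methyl ends up axial and trans to the B5 oxygen. Carbon A5 is controlled by the (Z) geometry of the alkene and the anti course of the addition, the migrating bond entering on the face opposite to the new B1–B2 bond, which places the two methyl groups as in the target. The step needs C–C bond formation to win over proton-initiated ring expansion of the alkenylcyclobutane and over proton loss from the A5 cation; the silyl ether (no acidic OH), the proton-scavenging methylaluminium reagent, low temperature and dilution are meant to secure this, and strain release should make the shift faster than elimination. Aqueous acid then protonates the regiodefined enolate 14 to give 15.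

Step 8
Reactants: 15 (2S,4S)-2-(benzyloxy)-4-methyl-4-[(1R)-1-methyl-2-oxocyclopentyl]cyclohexan-1-one
Product: 16 (2R)-2-[(1S,3S,4R)-3-(benzyloxy)-4-hydroxy-1,4-dimethylcyclohexyl]-2-methylcyclopentan-1-one
Conditions: MeMgBr (1.3 equiv, Et2O), CH2Cl2, −78 °C; aq. NH4Cl
Reagents that add atoms: methylmagnesium bromide, C[Mg]Br
Why: Chelation-controlled Grignard addition: the α-benzyloxy ketone at B4 is activated and unhindered, whereas the A1 ketone is shielded by quaternary A5, so one equivalent should add at B4 only. Attack on the chelate from the face of the axial B5 hydrogen should place the new hydroxyl cis to the benzyloxy group; this centre is removed in step 9.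

Step 9
Reactants: 16 (2R)-2-[(1S,3S,4R)-3-(benzyloxy)-4-hydroxy-1,4-dimethylcyclohexyl]-2-methylcyclopentan-1-one
Product: 17 (2R)-2-[(1S,5S)-5-(benzyloxy)-1,4-dimethylcyclohex-3-en-1-yl]-2-methylcyclopentan-1-one
Conditions: Burgess reagent (2 equiv), toluene, 60 °C
Reagents that add atoms: none
Why: Burgess dehydration is a syn elimination through the sulfamate ester; with the hydroxyl cis to the benzyloxy group the B5 hydrogen is anti and cannot be reached, so no enol ether should form, and the cis hydrogen on B3 should give the more substituted endocyclic B3=B4 alkene in preference to the exocyclic one. The reagent is neutral and leaves the ketone and benzyl ether alone.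

Step 10
Reactants: 17 (2R)-2-[(1S,5S)-5-(benzyloxy)-1,4-dimethylcyclohex-3-en-1-yl]-2-methylcyclopentan-1-one
Product: 18 ({[(1S,5S)-2,5-dimethyl-5-[(1S)-1-methyl-2-methylidenecyclopentyl]cyclohex-2-en-1-yl]oxy}methyl)benzene
Conditions: Ph3PCH3Br (4 equiv), KOt-Bu (4 equiv), toluene, 90 °C
Reagents that add atoms: methyltriphenylphosphonium bromide, C[P+](c1ccccc1)(c1ccccc1)c1ccccc1.[Br-]
Why: Wittig methylenation under the hot alkoxide conditions used for hindered, enolisable ketones; A5 is quaternary, so no stereocentre can be lost, and the allylic benzyl ether is not acidic enough to react.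

Step 11
Reactants: 18 ({[(1S,5S)-2,5-dimethyl-5-[(1S)-1-methyl-2-methylidenecyclopentyl]cyclohex-2-en-1-yl]oxy}methyl)benzene
Product: 19 (1S,5S)-2,5-dimethyl-5-[(1S)-1-methyl-2-methylidenecyclopentyl]cyclohex-2-en-1-ol
Conditions: lithium 4,4'-di-tert-butylbiphenylide (LiDBB, 4 equiv), THF, −78 °C; aq. NH4Cl
Reagents that add atoms: none
Why: Reductive debenzylation by electron transfer: the electron enters the phenyl ring and the benzylic C–O bond breaks, leaving the B5–O bond and both isolated alkenes untouched. A Lewis-acid cleavage is avoided because it could ionise the allylic ether or protonate the exocyclic alkene.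

Step 12
Reactants: 20 caffeic acid
Product: 22 (2E)-3-{3,4-bis[(tert-butyldimethylsilyl)oxy]phenyl}prop-2-enoic acid, via silyl ester 21 (not isolated)
Conditions: TBSCl (3.5 equiv), imidazole (7 equiv), DMF, rt; then AcOH–THF–H2O, rt
Reagents that add atoms: tert-butyldimethylsilyl chloride, CC(C)(C)[Si](C)(C)Cl
Why: Exhaustive silylation followed by selective hydrolysis of the labile silyl ester; aryl silyl ethers are stable to aqueous acetic acid, and the (E) alkene is untouched.

Step 13
Reactants: 19 (1S,5S)-2,5-dimethyl-5-[(1S)-1-methyl-2-methylidenecyclopentyl]cyclohex-2-en-1-ol, 22 (2E)-3-{3,4-bis[(tert-butyldimethylsilyl)oxy]phenyl}prop-2-enoic acid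
Product: 23 (1S,5S)-2,5-dimethyl-5-[(1S)-1-methyl-2-methylidenecyclopentyl]cyclohex-2-en-1-yl (2E)-3-{3,4-bis[(tert-butyldimethylsilyl)oxy]phenyl}prop-2-enoate
Conditions: EDC·HCl (2 equiv), DMAP (1 equiv), CH2Cl2, 0 °C to rt
Reagents that add atoms: none
Why: Steglich esterification; the acyl group is transferred to the oxygen and the B5–O bond is never broken, so B5 is retained, and the mild neutral conditions should not ionise the allylic system.

Step 14
Reactants: 23 (1S,5S)-2,5-dimethyl-5-[(1S)-1-methyl-2-methylidenecyclopentyl]cyclohex-2-en-1-yl (2E)-3-{3,4-bis[(tert-butyldimethylsilyl)oxy]phenyl}prop-2-enoate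
Product: 24 (1S,5S)-2,5-dimethyl-5-[(1S)-1-methyl-2-methylidenecyclopentyl]cyclohex-2-en-1-yl (2E)-3-(3,4-dihydroxyphenyl)prop-2-enoate
Conditions: TBAF (2.2 equiv), AcOH (2.5 equiv), THF, 0 °C, under argon
Reagents that add atoms: none
Why: Fluoride cleavage of aryl silyl ethers; acetic acid keeps the catechol protonated, which should prevent air oxidation and ester cleavage, and neither alkene nor the allylic ester reacts.

## Compound list

1 | 2-butyne | CC#CC | starting material
2 | cyclobutanone | O=C1CCC1 | starting material
3 | diisopropoxy(η2-but-2-yne)titanium (titanacyclopropene) | CC1=C(C)[Ti]1(OC(C)C)OC(C)C | intermediate (not isolated)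
4 | spiro oxatitanacyclopentene from 3 and 2 | CC1=C(C)C2(CCC2)O[Ti]1(OC(C)C)OC(C)C | intermediate (not isolated)
5 | 1-[(2Z)-3-iodobut-2-en-2-yl]cyclobutan-1-ol | I/C(C)=C(/C)C1(O)CCC1 | intermediate
6 | triethyl({1-[(2Z)-3-iodobut-2-en-2-yl]cyclobutyl}oxy)silane | I/C(C)=C(/C)C1(O[Si](CC)(CC)CC)CCC1 | intermediate
7 | methyl (2S)-oxirane-2-carboxylate | COC(=O)[C@@H]1CO1 | starting material
8 | alkenyllithium from 6 (lithium cis to the cyclobutyl carbon) | [Li]/C(C)=C(/C)C1(O[Si](CC)(CC)CC)CCC1 | intermediate (not isolated)
9 | alkenylmagnesium bromide from 8 (same geometry) | Br[Mg]/C(C)=C(/C)C1(O[Si](CC)(CC)CC)CCC1 | intermediate (not isolated)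
10 | methyl (2S,4Z)-2-hydroxy-4-methyl-5-{1-[(triethylsilyl)oxy]cyclobutyl}hex-4-enoate | COC(=O)[C@@H](O)C/C(C)=C(/C)C1(O[Si](CC)(CC)CC)CCC1 | intermediate
11 | methyl (2S,4Z)-2-(benzyloxy)-4-methyl-5-{1-[(triethylsilyl)oxy]cyclobutyl}hex-4-enoate | COC(=O)[C@@H](OCc1ccccc1)C/C(C)=C(/C)C1(O[Si](CC)(CC)CC)CCC1 | intermediate
12 | (2S,4Z)-2-(benzyloxy)-N-methoxy-N,4-dimethyl-5-{1-[(triethylsilyl)oxy]cyclobutyl}hex-4-enamide | CON(C)C(=O)[C@@H](OCc1ccccc1)C/C(C)=C(/C)C1(O[Si](CC)(CC)CC)CCC1 | intermediate
13 | (4S,6Z)-4-(benzyloxy)-6-methyl-7-{1-[(triethylsilyl)oxy]cyclobutyl}octa-1,6-dien-3-one | C=CC(=O)[C@@H](OCc1ccccc1)C/C(C)=C(/C)C1(O[Si](CC)(CC)CC)CCC1 | intermediate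
14 | {[(4S,6S)-6-(benzyloxy)-4-methyl-4-[(1R)-1-methyl-2-oxocyclopentyl]cyclohex-1-en-1-yl]oxy}(dimethyl)aluminium | O=C1CCC[C@]1(C)[C@@]1(C)CC=C(O[Al](C)C)[C@@H](OCc2ccccc2)C1 | intermediate (not isolated)
15 | (2S,4S)-2-(benzyloxy)-4-methyl-4-[(1R)-1-methyl-2-oxocyclopentyl]cyclohexan-1-one | O=C1CCC[C@]1(C)[C@@]1(C)CCC(=O)[C@@H](OCc2ccccc2)C1 | intermediate
16 | (2R)-2-[(1S,3S,4R)-3-(benzyloxy)-4-hydroxy-1,4-dimethylcyclohexyl]-2-methylcyclopentan-1-one | O=C1CCC[C@]1(C)[C@@]1(C)CC[C@@](C)(O)[C@@H](OCc2ccccc2)C1 | intermediate
17 | (2R)-2-[(1S,5S)-5-(benzyloxy)-1,4-dimethylcyclohex-3-en-1-yl]-2-methylcyclopentan-1-one | O=C1CCC[C@]1(C)[C@@]1(C)CC=C(C)[C@@H](OCc2ccccc2)C1 | intermediate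
18 | ({[(1S,5S)-2,5-dimethyl-5-[(1S)-1-methyl-2-methylidenecyclopentyl]cyclohex-2-en-1-yl]oxy}methyl)benzene | C=C1CCC[C@]1(C)[C@@]1(C)CC=C(C)[C@@H](OCc2ccccc2)C1 | intermediate
19 | (1S,5S)-2,5-dimethyl-5-[(1S)-1-methyl-2-methylidenecyclopentyl]cyclohex-2-en-1-ol | C=C1CCC[C@]1(C)[C@@]1(C)CC=C(C)[C@@H](O)C1 | intermediate
20 | caffeic acid | OC(=O)/C=C/c1ccc(O)c(O)c1 | starting material
21 | tert-butyldimethylsilyl (2E)-3-{3,4-bis[(tert-butyldimethylsilyl)oxy]phenyl}prop-2-enoate | CC(C)(C)[Si](C)(C)OC(=O)/C=C/c1ccc(O[Si](C)(C)C(C)(C)C)c(O[Si](C)(C)C(C)(C)C)c1 | intermediate (not isolated)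
22 | (2E)-3-{3,4-bis[(tert-butyldimethylsilyl)oxy]phenyl}prop-2-enoic acid | OC(=O)/C=C/c1ccc(O[Si](C)(C)C(C)(C)C)c(O[Si](C)(C)C(C)(C)C)c1 | intermediate
23 | (1S,5S)-2,5-dimethyl-5-[(1S)-1-methyl-2-methylidenecyclopentyl]cyclohex-2-en-1-yl (2E)-3-{3,4-bis[(tert-butyldimethylsilyl)oxy]phenyl}prop-2-enoate | C=C1CCC[C@]1(C)[C@@]1(C)CC=C(C)[C@@H](OC(=O)/C=C/c2ccc(O[Si](C)(C)C(C)(C)C)c(O[Si](C)(C)C(C)(C)C)c2)C1 | intermediate
24 | (1S,5S)-2,5-dimethyl-5-[(1S)-1-methyl-2-methylidenecyclopentyl]cyclohex-2-en-1-yl (2E)-3-(3,4-dihydroxyphenyl)prop-2-enoate | C=C1CCC[C@]1(C)[C@@]1(C)CC=C(C)[C@@H](OC(=O)/C=C/c2ccc(O)c(O)c2)C1 | target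

## Step count and least certain steps

Total: 14 steps. Longest linear sequence: 13 steps (steps 1 to 11, 13 and 14); step 12 is a one-step side branch.

Step 7 (key step). The most likely failure is that C–C bond formation loses to proton-driven processes: protonation of the tetrasubstituted alkene followed by ring enlargement without cyclisation, or proton loss from the A5 cation. The alkene has to create a quaternary carbon in a six-membered closure onto a moderately electrophilic enone, so the desired path may be slow. Bond rotation before the shift would also erode the A5/B1 relation, and the vinyl ketone can polymerise. The fallback uses a stronger, well-precedented initiator and sets out from 12.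
- Ethynylmagnesium bromide (THF, −78 to 0 °C) should give the ynone (4S,6Z)-4-(benzyloxy)-6-methyl-7-{1-[(triethylsilyl)oxy]cyclobutyl}oct-6-en-1-yn-3-one F1.
- Double addition of methanol (MeOH, catalytic K2CO3, 0 °C) should give the β-keto acetal (4S,6Z)-4-(benzyloxy)-1,1-dimethoxy-6-methyl-7-{1-[(triethylsilyl)oxy]cyclobutyl}oct-6-en-3-one F2.
- SnCl4 in CH2Cl2 at −78 °C should ionise the acetal and start a Prins cyclisation ended by pinacol-type ring enlargement of the silyloxycyclobutane (the known acetal-initiated Prins–pinacol class), giving the methoxy diketone (2S,4S)-2-(benzyloxy)-5-methoxy-4-methyl-4-[(1R)-1-methyl-2-oxocyclopentyl]cyclohexan-1-one F3.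
- DBU should eliminate methanol to the enedione (4R,6S)-6-(benzyloxy)-4-methyl-4-[(1R)-1-methyl-2-oxocyclopentyl]cyclohex-2-en-1-one F4.
- Conjugate reduction with [(Ph3P)CuH]6 returns to the route at 15.

Step 3. Transfer of the hindered tetrasubstituted alkenyl group to the epoxide may be slow, allowing attack at the ester or O-to-C silyl migration in 8 to intervene. The fallback moves the stereocentre-forming event to an auxiliary-controlled alkylation and sets out from 6.
- Iodine–lithium exchange and trapping with monomeric formaldehyde at −78 °C should give (2Z)-2-methyl-3-{1-[(triethylsilyl)oxy]cyclobutyl}but-2-en-1-ol F5.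
- MsCl/Et3N followed by LiBr (THF, 0 °C) should give {1-[(2Z)-4-bromo-3-methylbut-2-en-2-yl]cyclobutoxy}(triethyl)silane F6, kept cold and used at once.
- Commercial (4R)-4-benzyl-1,3-oxazolidin-2-one is acylated (n-BuLi, benzyloxyacetyl chloride) to (4R)-4-benzyl-3-[(benzyloxy)acetyl]-1,3-oxazolidin-2-one F7.
- The sodium enolate of F7 (NaHMDS, THF, −78 °C) is alkylated with F6 to give (4R)-4-benzyl-3-[(2S,4Z)-2-(benzyloxy)-4-methyl-5-{1-[(triethylsilyl)oxy]cyclobutyl}hex-4-enoyl]-1,3-oxazolidin-2-one F8, the (R) auxiliary directing the electrophile to the face that gives the (S) ether.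
- Transamination with MeNHOMe·HCl/AlMe3 returns to the route at 12.

Step 9. Regiocontrol may be lost through elimination into the methyl group, or through ionisation at B4 followed by hydride shift from B5, because tertiary sulfamates can react through ion pairs. The fallback installs the alkene by enolate chemistry, sets out from 15 and replaces steps 8 to 10.
- NaBH4 (MeOH, −78 °C) should reduce only the unhindered B4 ketone to (2R)-2-[(1S,3S)-3-(benzyloxy)-4-hydroxy-1-methylcyclohexyl]-2-methylcyclopentan-1-one F9 (either carbinol epimer serves).
- Wittig methylenation as in step 10 should give (2S,4S)-2-(benzyloxy)-4-methyl-4-[(1S)-1-methyl-2-methylidenecyclopentyl]cyclohexan-1-ol F10.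
- Dess–Martin periodinane should give (2S,4S)-2-(benzyloxy)-4-methyl-4-[(1S)-1-methyl-2-methylidenecyclopentyl]cyclohexan-1-one F11.
- Kinetic deprotonation at B3, away from the alkoxy-bearing carbon (KHMDS, PhNTf2, THF, −78 °C), should give (4S,6S)-6-(benzyloxy)-4-methyl-4-[(1S)-1-methyl-2-methylidenecyclopentyl]cyclohex-1-en-1-yl trifluoromethanesulfonate F12.
- Coupling with Me2CuLi returns to the route at 18.

Step 10. Enolisation of the hindered A1 ketone may outrun addition of the ylide and leave the conversion incomplete. The fallback is a two-stage Peterson olefination setting out from 17: Me3SiCH2Li with CeCl3 (THF, −78 °C) should add without enolisation to give (2R)-2-[(1S,5S)-5-(benzyloxy)-1,4-dimethylcyclohex-3-en-1-yl]-2-methyl-1-[(trimethylsilyl)methyl]cyclopentan-1-ol F13, and KH in THF should eliminate it to return at 18.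

## Further compounds

F1 | step 7 | (4S,6Z)-4-(benzyloxy)-6-methyl-7-{1-[(triethylsilyl)oxy]cyclobutyl}oct-6-en-1-yn-3-one | C#CC(=O)[C@@H](OCc1ccccc1)C/C(C)=C(/C)C1(O[Si](CC)(CC)CC)CCC1
F2 | step 7 | (4S,6Z)-4-(benzyloxy)-1,1-dimethoxy-6-methyl-7-{1-[(triethylsilyl)oxy]cyclobutyl}oct-6-en-3-one | COC(OC)CC(=O)[C@@H](OCc1ccccc1)C/C(C)=C(/C)C1(O[Si](CC)(CC)CC)CCC1
F3 | step 7 | (2S,4S)-2-(benzyloxy)-5-methoxy-4-methyl-4-[(1R)-1-methyl-2-oxocyclopentyl]cyclohexan-1-one (epimers at C5) | O=C1CCC[C@]1(C)[C@@]1(C)C(OC)CC(=O)[C@@H](OCc2ccccc2)C1
F4 | step 7 | (4R,6S)-6-(benzyloxy)-4-methyl-4-[(1R)-1-methyl-2-oxocyclopentyl]cyclohex-2-en-1-one | O=C1CCC[C@]1(C)[C@@]1(C)C=CC(=O)[C@@H](OCc2ccccc2)C1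
F5 | step 3 | (2Z)-2-methyl-3-{1-[(triethylsilyl)oxy]cyclobutyl}but-2-en-1-ol | OC/C(C)=C(/C)C1(O[Si](CC)(CC)CC)CCC1
F6 | step 3 | {1-[(2Z)-4-bromo-3-methylbut-2-en-2-yl]cyclobutoxy}(triethyl)silane | BrC/C(C)=C(/C)C1(O[Si](CC)(CC)CC)CCC1
F7 | step 3 | (4R)-4-benzyl-3-[(benzyloxy)acetyl]-1,3-oxazolidin-2-one | O=C(COCc1ccccc1)N1[C@H](Cc2ccccc2)COC1=O
F8 | step 3 | (4R)-4-benzyl-3-[(2S,4Z)-2-(benzyloxy)-4-methyl-5-{1-[(triethylsilyl)oxy]cyclobutyl}hex-4-enoyl]-1,3-oxazolidin-2-one | O=C([C@@H](OCc1ccccc1)C/C(C)=C(/C)C1(O[Si](CC)(CC)CC)CCC1)N1[C@H](Cc2ccccc2)COC1=O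
F9 | step 9 | (2R)-2-[(1S,3S)-3-(benzyloxy)-4-hydroxy-1-methylcyclohexyl]-2-methylcyclopentan-1-one (epimers at C4 of the cyclohexyl ring) | O=C1CCC[C@]1(C)[C@@]1(C)CCC(O)[C@@H](OCc2ccccc2)C1
F10 | step 9 | (2S,4S)-2-(benzyloxy)-4-methyl-4-[(1S)-1-methyl-2-methylidenecyclopentyl]cyclohexan-1-ol (epimers at C1) | C=C1CCC[C@]1(C)[C@@]1(C)CCC(O)[C@@H](OCc2ccccc2)C1
F11 | step 9 | (2S,4S)-2-(benzyloxy)-4-methyl-4-[(1S)-1-methyl-2-methylidenecyclopentyl]cyclohexan-1-one | C=C1CCC[C@]1(C)[C@@]1(C)CCC(=O)[C@@H](OCc2ccccc2)C1
F12 | step 9 | (4S,6S)-6-(benzyloxy)-4-methyl-4-[(1S)-1-methyl-2-methylidenecyclopentyl]cyclohex-1-en-1-yl trifluoromethanesulfonate | C=C1CCC[C@]1(C)[C@@]1(C)CC=C(OS(=O)(=O)C(F)(F)F)[C@@H](OCc2ccccc2)C1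
F13 | step 10 | (2R)-2-[(1S,5S)-5-(benzyloxy)-1,4-dimethylcyclohex-3-en-1-yl]-2-methyl-1-[(trimethylsilyl)methyl]cyclopentan-1-ol (epimers at C1) | C[Si](C)(C)CC1(O)CCC[C@]1(C)[C@@]1(C)CC=C(C)[C@@H](OCc2ccccc2)C1
A1 | alternative 1 | 6-(6-methyl-1,4-dioxaspiro[4.4]non-6-yl)bicyclo[4.1.0]heptan-2-ol, hydroxyl syn to the cyclopropane methylene | O1CCOC12CCC[C@]2(C)[C@@]12C[C@H]2[C@@H](O)CCC1
A2 | alternative 1 | 3-(6-methyl-1,4-dioxaspiro[4.4]non-6-yl)cyclohex-2-en-1-ol | O1CCOC12CCC[C@]2(C)C1=C[C@@H](O)CCC1
A3 | alternative 2 | 5-[2-(tert-butyldimethylsilyloxy)-1-methylcyclopentyl]-2,5-dimethyl-3-(trimethylsilyl)cyclohex-2-en-1-one | CC(C)(C)[Si](C)(C)O[C@@H]1CCC[C@]1(C)[C@@]1(C)CC([Si](C)(C)C)=C(C)C(=O)C1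
A4 | alternative 2 | 3-[2-(tert-butyldimethylsilyloxy)-1-methylcyclopentyl]-3-methylcyclobutan-1-one | CC(C)(C)[Si](C)(C)O[C@@H]1CCC[C@]1(C)C1(C)CC(=O)C1
A5 | alternative 3 | methyl 2-methyl-2-(8-methyl-1,4-dioxaspiro[4.5]dec-8-yl)-5-oxocyclopentane-1-carboxylate | COC(=O)[C@H]1C(=O)CC[C@]1(C)C1(C)CCC2(CC1)OCCO2
A6 | alternative 3 | methyl 2-diazo-6-(8-methyl-1,4-dioxaspiro[4.5]dec-8-yl)-3-oxoheptanoate | COC(=O)C(=[N+]=[N-])C(=O)CC[C@H](C)C1(C)CCC2(CC1)OCCO2
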